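**Plan**

1. Skeleton numbers are those of the germacrane ring (C1–C10 ring, C11–C13 acrylate unit on C7, C14 on C10, C15 on C4). The retrosynthesis first cuts C4–C5 and C6–O in one oxidative event, which opens the ten-membered ring and the lactone to an acyclic formyl acid; it then cuts C7–C8 (2-(alkoxycarbonyl)allylation) and C1=C10 (olefination).
2. Enabling feature: the 1,4-dioxygen pattern O–C15–C4–C5–C6–O. C4 is α to the C15 formyl group (enamine, then a 3π-electron radical cation), and C5=C6 is the γ,δ-alkene of the C12 acid (4-pentenoic acid unit C12–C11–C7–C6=C5), so a carbon radical at C4 and the carboxylate oxygen can add across the same alkene.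
3. Forward: C1=C10 by Horner–Wadsworth–Emmons olefination, C7–C8 by chromium-catalysed allylation with an acrolein-derived dienyl bromide, angelate on C8, one acid step to unveil CHO and CO2H, then the key closure (carbocycle first, lactone second, same step), reduction and desilylation.
4. Stereochemistry: C7 and C8 from the catalyst-controlled syn allylation; C4 from the imidazolidinone catalyst; C6 from C7 (trans lactone closure); C1=C10 geometry from the E-selective olefination; angelate geometry from angelic acid.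

Key step: step 13

Assumption: the senses of induction of the chromium–bis(oxazoline) catalyst (step 10) and of the imidazolidinone (step 13) follow the accepted models; should either prove opposite, the antipodal ligand or catalyst would be used with no other change.

**Route**

Step 1
Reactants: 1 cyclopentene
Product: 2 5,5-dimethoxypentanal
Conditions: O3, MeOH/CH2Cl2, TsOH (cat.), −78 °C; then NaHCO3, Me2S, −78 °C to rt
Reagents that add atoms: ozone [O-][O+]=O; methanol CO
Why: Ozonolysis in acidic methanol should acetalise one terminus and leave the other as a methoxy hydroperoxide that Me2S reduces to the aldehyde, so C1 (CHO) and C15 (acetal) are differentiated in one operation.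

Step 2
Reactants: 3 triethyl phosphonoacetate; 4 (2-bromoethoxy)(tert-butyl)dimethylsilane
Product: 5 ethyl 4-[(tert-butyldimethylsilyl)oxy]-2-(diethoxyphosphoryl)butanoate (racemic)
Conditions: NaH, DMSO, rt to 60 °C
Reagents that add atoms: none
Why: SN2 C-alkylation of the stabilised phosphonoacetate carbanion by a primary bromide should install the C9–C8 unit on the future C10.

Step 3
Reactants: 5 ethyl 4-[(tert-butyldimethylsilyl)oxy]-2-(diethoxyphosphoryl)butanoate; 2 5,5-dimethoxypentanal
Product: 6 ethyl (2E)-2-{2-[(tert-butyldimethylsilyl)oxy]ethyl}-7,7-dimethoxyhept-2-enoate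
Conditions: NaH, THF, 0 °C to rt
Reagents that add atoms: none
Why: Horner–Wadsworth–Emmons olefination of an aliphatic aldehyde with an α-substituted phosphonoacetate should give mainly the E enoate (ester trans to C2), which is the C1=C10 geometry of the target; the minor Z isomer would be removed by chromatography.

Step 4
Reactants: 6 ethyl (2E)-2-{2-[(tert-butyldimethylsilyl)oxy]ethyl}-7,7-dimethoxyhept-2-enoate
Product: 7 (2E)-2-{2-[(tert-butyldimethylsilyl)oxy]ethyl}-7,7-dimethoxyhept-2-en-1-ol
Conditions: i-Bu2AlH (2.2 equiv), CH2Cl2, −78 °C; Rochelle salt work-up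
Reagents that add atoms: none
Why: 1,2-Reduction of the conjugated ester by i-Bu2AlH should give the C14 allylic alcohol and leave the acetal and silyl ether untouched.

Step 5
Reactants: 7 (2E)-2-{2-[(tert-butyldimethylsilyl)oxy]ethyl}-7,7-dimethoxyhept-2-en-1-ol
Product: 8 (3E)-1-[(tert-butyldimethylsilyl)oxy]-3-{[(tert-butyldiphenylsilyl)oxy]methyl}-8,8-dimethoxyoct-3-ene
Conditions: t-BuPh2SiCl, imidazole, CH2Cl2, 0 °C to rt
Reagents that add atoms: tert-butyl(chloro)diphenylsilane CC(C)(C)[Si](Cl)(c1ccccc1)c1ccccc1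
Why: Standard silylation of the primary allylic alcohol; the tert-butyldiphenylsilyl ether is chosen because it should outlast the acidic steps 6 and 12.

Step 6
Reactants: 8 (3E)-1-[(tert-butyldimethylsilyl)oxy]-3-{[(tert-butyldiphenylsilyl)oxy]methyl}-8,8-dimethoxyoct-3-ene
Product: 9 (3E)-3-{[(tert-butyldiphenylsilyl)oxy]methyl}-8,8-dimethoxyoct-3-en-1-ol
Conditions: PPTS (cat.), MeOH, 0 °C to rt
Reagents that add atoms: none
Why: Mild acid methanolysis should cleave the primary tert-butyldimethylsilyl ether much faster than the tert-butyldiphenylsilyl ether, and in methanol the dimethyl acetal is only exchanged with itself.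

Step 7
Reactants: 9 (3E)-3-{[(tert-butyldiphenylsilyl)oxy]methyl}-8,8-dimethoxyoct-3-en-1-ol
Product: 10 (3E)-3-{[(tert-butyldiphenylsilyl)oxy]methyl}-8,8-dimethoxyoct-3-enal
Conditions: Dess–Martin periodinane, NaHCO3, CH2Cl2, 0 °C; used crude at once
Reagents that add atoms: none
Why: Buffered Dess–Martin oxidation should give the β,γ-unsaturated C8 aldehyde without moving the C1=C10 double bond into conjugation.

Step 8
Reactants: 11 acrolein; 12 tert-butyl acrylate
Product: 13 tert-butyl 3-hydroxy-2-methylidenepent-4-enoate (racemic)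
Conditions: DABCO (cat.), neat, rt
Reagents that add atoms: none
Why: Morita–Baylis–Hillman coupling should assemble C5–C7 and C11–C13 in one step; the stereocentre is removed in step 9.

Step 9
Reactants: 13 tert-butyl 3-hydroxy-2-methylidenepent-4-enoate
Product: 14 tert-butyl (2Z)-2-(bromomethyl)penta-2,4-dienoate
Conditions: PBr3 (0.4 equiv), Et2O, −10 °C; used at once
Reagents that add atoms: phosphorus tribromide BrP(Br)Br
Why: Bromination with allylic transposition (SN2') should give the conjugated primary bromide as the favoured Z isomer (vinyl trans to the ester), as is usual for Morita–Baylis–Hillman alcohols.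

Step 10
Reactants: 10 (3E)-3-{[(tert-butyldiphenylsilyl)oxy]methyl}-8,8-dimethoxyoct-3-enal; 14 tert-butyl (2Z)-2-(bromomethyl)penta-2,4-dienoate
Product: 16 tert-butyl (3R,4R,6E)-6-{[(tert-butyldiphenylsilyl)oxy]methyl}-3-ethenyl-4-hydroxy-11,11-dimethoxy-2-methylideneundec-6-enoate, via trimethylsilyl ether 15 (not isolated)
Conditions: CrCl2 (10 mol %), (S,S)-1,8-bis(4-isopropyl-4,5-dihydrooxazol-2-yl)-3,6-diphenyl-9H-carbazole (12 mol %), Mn, Me3SiCl, i-Pr2NEt, THF, 0 °C; then PPTS, MeOH, rt
Reagents that add atoms: none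
Why: In this catalytic asymmetric Nozaki–Hiyama–Kishi allylation the 2-(alkoxycarbonyl)allylchromium reagent should add through its γ-carbon (C7) in a closed chair transition state with the vinyl group cis to CH2Cr, giving the syn C7/C8 adduct with the absolute sense set by the ligand, while the tert-butyl ester prevents lactonisation onto the C8 hydroxyl.

Step 11
Reactants: 16 tert-butyl (3R,4R,6E)-6-{[(tert-butyldiphenylsilyl)oxy]methyl}-3-ethenyl-4-hydroxy-11,11-dimethoxy-2-methylideneundec-6-enoate
Product: 17 tert-butyl (3R,4R,6E)-6-{[(tert-butyldiphenylsilyl)oxy]methyl}-3-ethenyl-11,11-dimethoxy-4-{[(2Z)-2-methylbut-2-enoyl]oxy}-2-methylideneundec-6-enoate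
Conditions: angelic acid, 2,4,6-trichlorobenzoyl chloride, Et3N, toluene, rt; then 16, 80 °C
Reagents that add atoms: angelic acid C/C=C(/C)C(=O)O
Why: Yamaguchi-type mixed-anhydride esterification without a nucleophilic catalyst should acylate the hindered C8 alcohol while keeping the Z geometry of the angelate.

Step 12
Reactants: 17 tert-butyl (3R,4R,6E)-6-{[(tert-butyldiphenylsilyl)oxy]methyl}-3-ethenyl-11,11-dimethoxy-4-{[(2Z)-2-methylbut-2-enoyl]oxy}-2-methylideneundec-6-enoate
Product: 18 (3R,4R,6E)-6-{[(tert-butyldiphenylsilyl)oxy]methyl}-3-ethenyl-4-{[(2Z)-2-methylbut-2-enoyl]oxy}-2-methylidene-11-oxoundec-6-enoic acid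
Conditions: CF3CO2H/CH2Cl2 (1:4), H2O (5 equiv), 0 °C to rt; used at once
Reagents that add atoms: water O
Why: Acid should cleave the tert-butyl ester (loss of 2-methylpropene) and hydrolyse the dimethyl acetal in the same flask, unveiling both the C12 acid and the C15 aldehyde, while the tert-butyldiphenylsilyl ether and the angelate survive.

Step 13
Reactants: 18 (3R,4R,6E)-6-{[(tert-butyldiphenylsilyl)oxy]methyl}-3-ethenyl-4-{[(2Z)-2-methylbut-2-enoyl]oxy}-2-methylidene-11-oxoundec-6-enoic acid
Product: 20 (1(10)E,4R,6R,7S,8R)-8-angeloyloxy-14-[(tert-butyldiphenylsilyl)oxy]-15-oxogermacra-1(10),11(13)-dien-12,6-olide, via enamine 19 (not isolated)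
Conditions: (2S,5S)-5-benzyl-2-tert-butyl-3-methylimidazolidin-4-one·CF3CO2H (30 mol %), Cu(OTf)2 (2.5 equiv), CF3CO2Na (2.5 equiv), H2O (2 equiv), i-PrCN/DME, rt, 18 added over 12 h (final 2 mM)
Reagents that add atoms: none
Why: Proposed new method: the catalyst condenses with the formyl group to give E-enamine 19, which Cu(OTf)2 oxidises by one electron to a 3π-electron radical cation electrophilic at C4; this adds to the unsubstituted terminus C5 of the C5=C6 vinyl group, the secondary C6 radical is captured by divalent copper held on the C12 carboxylate, the resulting trivalent alkylcopper carboxylate closes C6–O by reductive elimination, and hydrolysis of the iminium ion releases 20 and the catalyst. The closest known reaction types are the SOMO-catalysed enantioselective intramolecular α-alkylation of aldehydes with unactivated olefins (copper- or iron-based oxidants, five- to seven-membered rings) and the copper-mediated oxidative carbo-lactonisation of 4-pentenoic acids by carbon radicals; new are their combination and the ring size. The ten-membered carbocycle closes in the 10-endo-trig mode (attack at the terminal CH2, both alkene carbons in the ring) and the γ-lactone by a 5-exo C–O closure through a six-membered cupracycle. C4 is set by the catalyst, because in the E-enamine radical cation turned away from the tert-butyl group the benzyl group covers the Re face of C4, so C5 should bond on the Si face and give 4R; C6 is set by C7, because the C–O bond should form with C5 and C8 trans on the new lactone (6R, trans-fused), the arrangement that leaves the ten-membered ring free of eclipsing about C6–C7. The step needs site selectivity among three alkenes and ring closure over oligomerisation: the electrophilic radical cation should prefer the electron-richer monosubstituted C5=C6 over the electron-poor acrylic C11=C13, C1=C10 can only be reached by 5-endo or 4-exo closure, and slow addition at high dilution suppresses the intermolecular path.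

Step 14
Reactants: 20 (1(10)E,4R,6R,7S,8R)-8-angeloyloxy-14-[(tert-butyldiphenylsilyl)oxy]-15-oxogermacra-1(10),11(13)-dien-12,6-olide
Product: 21 (1(10)E,4R,6R,7S,8R)-8-angeloyloxy-14-[(tert-butyldiphenylsilyl)oxy]-15-hydroxygermacra-1(10),11(13)-dien-12,6-olide
Conditions: NaBH4, CeCl3·7H2O, MeOH/THF, −78 °C
Reagents that add atoms: none
Why: Luche reduction at low temperature should reduce the aldehyde far faster than it adds hydride in the conjugate sense to the α-methylene lactone, and the cold, non-basic medium should leave the α-formyl stereocentre C4 unepimerised.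

Step 15
Reactants: 21 (1(10)E,4R,6R,7S,8R)-8-angeloyloxy-14-[(tert-butyldiphenylsilyl)oxy]-15-hydroxygermacra-1(10),11(13)-dien-12,6-olide
Product: 22 (1(10)E,4R,6R,7S,8R)-8-angeloyloxy-14,15-dihydroxygermacra-1(10),11(13)-dien-12,6-olide (CNP0262807.1)
Conditions: HF·pyridine, pyridine, THF, 0 °C to rt
Reagents that add atoms: none
Why: Buffered fluoride should cleave the Si–O bond without the basic conditions that would invite Michael addition to the α-methylene lactone or acyl migration.

**Compound list**

1 | cyclopentene | C1=CCCC1 | starting material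
2 | 5,5-dimethoxypentanal | COC(OC)CCCC=O | intermediate
3 | triethyl phosphonoacetate | CCOC(=O)CP(=O)(OCC)OCC | starting material
4 | (2-bromoethoxy)(tert-butyl)dimethylsilane | BrCCO[Si](C)(C)C(C)(C)C | starting material
5 | ethyl 4-[(tert-butyldimethylsilyl)oxy]-2-(diethoxyphosphoryl)butanoate (racemic) | CCOC(=O)C(CCO[Si](C)(C)C(C)(C)C)P(=O)(OCC)OCC | intermediate
6 | ethyl (2E)-2-{2-[(tert-butyldimethylsilyl)oxy]ethyl}-7,7-dimethoxyhept-2-enoate | CCOC(=O)/C(CCO[Si](C)(C)C(C)(C)C)=C/CCCC(OC)OC | intermediate
7 | (2E)-2-{2-[(tert-butyldimethylsilyl)oxy]ethyl}-7,7-dimethoxyhept-2-en-1-ol | OC/C(CCO[Si](C)(C)C(C)(C)C)=C/CCCC(OC)OC | intermediate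
8 | (3E)-1-[(tert-butyldimethylsilyl)oxy]-3-{[(tert-butyldiphenylsilyl)oxy]methyl}-8,8-dimethoxyoct-3-ene | CC(C)(C)[Si](C)(C)OCC/C(CO[Si](c1ccccc1)(c1ccccc1)C(C)(C)C)=C\CCCC(OC)OC | intermediate
9 | (3E)-3-{[(tert-butyldiphenylsilyl)oxy]methyl}-8,8-dimethoxyoct-3-en-1-ol | OCC/C(CO[Si](c1ccccc1)(c1ccccc1)C(C)(C)C)=C\CCCC(OC)OC | intermediate
10 | (3E)-3-{[(tert-butyldiphenylsilyl)oxy]methyl}-8,8-dimethoxyoct-3-enal | O=CC/C(CO[Si](c1ccccc1)(c1ccccc1)C(C)(C)C)=C\CCCC(OC)OC | intermediate
11 | acrolein | C=CC=O | starting material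
12 | tert-butyl acrylate | C=CC(=O)OC(C)(C)C | starting material
13 | tert-butyl 3-hydroxy-2-methylidenepent-4-enoate (racemic) | C=CC(O)C(=C)C(=O)OC(C)(C)C | intermediate
14 | tert-butyl (2Z)-2-(bromomethyl)penta-2,4-dienoate | BrC/C(C(=O)OC(C)(C)C)=C\C=C | intermediate
15 | tert-butyl (3R,4R,6E)-6-{[(tert-butyldiphenylsilyl)oxy]methyl}-3-ethenyl-11,11-dimethoxy-2-methylidene-4-[(trimethylsilyl)oxy]undec-6-enoate | COC(OC)CCC/C=C(/CO[Si](c1ccccc1)(c1ccccc1)C(C)(C)C)C[C@@H](O[Si](C)(C)C)[C@@H](C(=C)C(=O)OC(C)(C)C)C=C | intermediate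
16 | tert-butyl (3R,4R,6E)-6-{[(tert-butyldiphenylsilyl)oxy]methyl}-3-ethenyl-4-hydroxy-11,11-dimethoxy-2-methylideneundec-6-enoate | COC(OC)CCC/C=C(/CO[Si](c1ccccc1)(c1ccccc1)C(C)(C)C)C[C@@H](O)[C@@H](C(=C)C(=O)OC(C)(C)C)C=C | intermediate
17 | tert-butyl (3R,4R,6E)-6-{[(tert-butyldiphenylsilyl)oxy]methyl}-3-ethenyl-11,11-dimethoxy-4-{[(2Z)-2-methylbut-2-enoyl]oxy}-2-methylideneundec-6-enoate | COC(OC)CCC/C=C(/CO[Si](c1ccccc1)(c1ccccc1)C(C)(C)C)C[C@@H](OC(=O)/C(C)=C\C)[C@@H](C(=C)C(=O)OC(C)(C)C)C=C | intermediate
18 | (3R,4R,6E)-6-{[(tert-butyldiphenylsilyl)oxy]methyl}-3-ethenyl-4-{[(2Z)-2-methylbut-2-enoyl]oxy}-2-methylidene-11-oxoundec-6-enoic acid | O=CCCC/C=C(/CO[Si](c1ccccc1)(c1ccccc1)C(C)(C)C)C[C@@H](OC(=O)/C(C)=C\C)[C@@H](C(=C)C(=O)O)C=C | intermediate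
19 | E-enamine formed from the formyl group of 18 and N1 of (2S,5S)-5-benzyl-2-tert-butyl-3-methylimidazolidin-4-one | CN1C(=O)[C@H](Cc2ccccc2)N(/C=C/CC/C=C(/CO[Si](c2ccccc2)(c2ccccc2)C(C)(C)C)C[C@@H](OC(=O)/C(C)=C\C)[C@@H](C(=C)C(=O)O)C=C)[C@@H]1C(C)(C)C | intermediate
20 | (1(10)E,4R,6R,7S,8R)-8-angeloyloxy-14-[(tert-butyldiphenylsilyl)oxy]-15-oxogermacra-1(10),11(13)-dien-12,6-olide | C=C1C(=O)O[C@@H]2C[C@H](C=O)CC/C=C(/CO[Si](c3ccccc3)(c3ccccc3)C(C)(C)C)C[C@@H](OC(=O)/C(C)=C\C)[C@@H]12 | intermediate
21 | (1(10)E,4R,6R,7S,8R)-8-angeloyloxy-14-[(tert-butyldiphenylsilyl)oxy]-15-hydroxygermacra-1(10),11(13)-dien-12,6-olide | C=C1C(=O)O[C@@H]2C[C@H](CO)CC/C=C(/CO[Si](c3ccccc3)(c3ccccc3)C(C)(C)C)C[C@@H](OC(=O)/C(C)=C\C)[C@@H]12 | intermediate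
22 | (1(10)E,4R,6R,7S,8R)-8-angeloyloxy-14,15-dihydroxygermacra-1(10),11(13)-dien-12,6-olide | C=C1C(=O)O[C@@H]2C[C@H](CO)CC/C=C(/CO)C[C@@H](OC(=O)/C(C)=C\C)[C@@H]12 | target

**Step count and risks**

Total steps: 15. Longest linear sequence: 12 (steps 1, 3–7, 10–15 from cyclopentene).

Steps most likely to fail:

1. Step 13. The radical cation may be consumed by oligomerisation or over-oxidation before the slow 10-endo closure; closure may occur onto the acrylic alkene; the C6 radical may be lost by oxidative elimination instead of C–O bond formation; facial control at C6 may be poor. Fallback with known reaction types (auxiliary-controlled atom-transfer radical cyclisation, then lactonisation), setting out from 17 and coming back at 21. Selective hydrolysis of the acetal (PPTS, acetone/H2O) should give the aldehyde tert-butyl ester F1. Pinnick oxidation (NaClO2, NaH2PO4, 2-methyl-2-butene) should give the C15 acid F2. Pivaloyl chloride/Et3N, then (S)-4-benzyloxazolidin-2-one and LiCl, should give the imide F3. Soft enolisation (Bu2BOTf, i-Pr2NEt, −78 °C) and N-bromosuccinimide should give the α-bromo imide F4. CF3CO2H in CH2Cl2 should free the C12 acid F5. Bromine-atom-transfer radical cyclisation (Yb(OTf)3, Et3B/O2, CH2Cl2, high dilution; the chelated auxiliary directs attack at C4 as in its enolate alkylations) should give the ten-membered C6 bromide F6. NaHCO3 in DMF should close F6 by carboxylate displacement to the lactone imide F7; the trans-fused isomer is separated if both form. LiBH4/MeOH in THF at −20 °C should then cleave the imide to the alcohol 21. This costs four extra steps.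

2. Step 10. The β,γ-unsaturated aldehyde may isomerise into conjugation; the pentadienyl-type chromium reagent may react through the wrong terminus; enantiofacial control may be insufficient. Fallback by acid-catalysed allylboration through a closed chair transition state, setting out from 14 and coming back at 16. Borylation of 14 (B2pin2, Pd2(dba)3, toluene, 50 °C) should give tert-butyl (2E)-2-[(4,4,5,5-tetramethyl-1,3,2-dioxaborolan-2-yl)methyl]penta-2,4-dienoate F8. Its addition to 10 under 3,3'-bis(2,4,6-triisopropylphenyl)-1,1'-binaphthyl-2,2'-diyl hydrogen phosphate (5 mol %) of the required handedness in toluene at −30 °C should give 16 after aqueous work-up. The vinyl group cis to CH2B fixes the syn relationship and the chiral acid fixes the face.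

3. Step 11. The angelate may isomerise to the tiglate during acylation of the hindered alcohol, or the acylation may stall. Fallback that builds the Z double bond on the ester, setting out from 16 and coming back at 17. Esterification of 16 with 2-[bis(2,2,2-trifluoroethoxy)phosphoryl]propanoic acid (EDC, DMAP, CH2Cl2) should give the phosphonate ester F9. Still–Gennari olefination of F9 with acetaldehyde (KN(SiMe3)2, 18-crown-6, THF, −78 °C) should give 17 with the Z geometry set kinetically.

Further compounds
F1 | step 13 | tert-butyl (3R,4R,6E)-6-{[(tert-butyldiphenylsilyl)oxy]methyl}-3-ethenyl-4-{[(2Z)-2-methylbut-2-enoyl]oxy}-2-methylidene-11-oxoundec-6-enoate | O=CCCC/C=C(/CO[Si](c1ccccc1)(c1ccccc1)C(C)(C)C)C[C@@H](OC(=O)/C(C)=C\C)[C@@H](C(=C)C(=O)OC(C)(C)C)C=C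
F2 | step 13 | carboxylic acid from F1 (C15 formyl group oxidised to CO2H, tert-butyl ester retained) | OC(=O)CCC/C=C(/CO[Si](c1ccccc1)(c1ccccc1)C(C)(C)C)C[C@@H](OC(=O)/C(C)=C\C)[C@@H](C(=C)C(=O)OC(C)(C)C)C=C
F3 | step 13 | N-acyl (S)-4-benzyloxazolidin-2-one imide of F2 | O=C(CCC/C=C(/CO[Si](c1ccccc1)(c1ccccc1)C(C)(C)C)C[C@@H](OC(=O)/C(C)=C\C)[C@@H](C(=C)C(=O)OC(C)(C)C)C=C)N1[C@@H](Cc2ccccc2)COC1=O
F4 | step 13 | α-bromo imide (bromine on C4, either epimer) | O=C(C(Br)CC/C=C(/CO[Si](c1ccccc1)(c1ccccc1)C(C)(C)C)C[C@@H](OC(=O)/C(C)=C\C)[C@@H](C(=C)C(=O)OC(C)(C)C)C=C)N1[C@@H](Cc2ccccc2)COC1=O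
F5 | step 13 | α-bromo imide with free C12 carboxylic acid | O=C(C(Br)CC/C=C(/CO[Si](c1ccccc1)(c1ccccc1)C(C)(C)C)C[C@@H](OC(=O)/C(C)=C\C)[C@@H](C(=C)C(=O)O)C=C)N1[C@@H](Cc2ccccc2)COC1=O
F6 | step 13 | ten-membered carbocycle with C6 bromide (either epimer), free C12 acid and C15 imide | OC(=O)C(=C)[C@H]1C(Br)C[C@H](C(=O)N2[C@@H](Cc3ccccc3)COC2=O)CC/C=C(/CO[Si](c3ccccc3)(c3ccccc3)C(C)(C)C)C[C@H]1OC(=O)/C(C)=C\C
F7 | step 13 | trans-fused 12,6-lactone with C15 imide | C=C1C(=O)O[C@@H]2C[C@H](C(=O)N3[C@@H](Cc4ccccc4)COC3=O)CC/C=C(/CO[Si](c3ccccc3)(c3ccccc3)C(C)(C)C)C[C@@H](OC(=O)/C(C)=C\C)[C@@H]12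
F8 | step 10 | tert-butyl (2E)-2-[(4,4,5,5-tetramethyl-1,3,2-dioxaborolan-2-yl)methyl]penta-2,4-dienoate | CC1(C)OB(C/C(C(=O)OC(C)(C)C)=C\C=C)OC1(C)C
F9 | step 11 | 2-[bis(2,2,2-trifluoroethoxy)phosphoryl]propanoate ester of 16 at the C8 oxygen | COC(OC)CCC/C=C(/CO[Si](c1ccccc1)(c1ccccc1)C(C)(C)C)C[C@@H](OC(=O)C(C)P(=O)(OCC(F)(F)F)OCC(F)(F)F)[C@@H](C(=C)C(=O)OC(C)(C)C)C=C
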